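The micromolar-hour is the unit I count in: Friday's 2.5 µM of enzyme over 10 h makes 25.0 µM·h of exposure, meaning enzyme concentration multiplied by time. Tuesday's flask gets 2.50 µM·h and Monday's 8.00 µM·h.

| flask | substrate | enzyme | remark | time |
|---|---|---|---|---|
| maple | 23 mM | 0.18 µM | run made earlier |  |
| elm | 23 mM | 1.7 µM | run made earlier |  |
| Tuesday's | 23 mM | 0.25 µM |  | 10 h |
| Monday's | 23 mM | 0.80 µM |  | 10 h |
| Friday's | 23 mM | 2.5 µM |  | 10 h |

| run | time / h | target / % | over-reaction product / % |
|---|---|---|---|
| maple | 0.417 | 0.1 | 0 |
| maple | 0.667 | 0.6 | 0 |
| maple | 1.00 | 1.0 | 2.3 |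
| maple | 1.33 | 1.6 | 2.2 |
| maple | 2.00 | 0.1 | 0 |
| maple | 3.00 | 2.1 | 0.7 |
| maple | 5.00 | 0.3 | 0.2 |
| elm | 0.667 | 3.4 | 0 |
| elm | 1.33 | 4.0 | 1.3 |
| elm | 2.00 | 8.0 | 0.4 |
| elm | 3.00 | 9.0 | 1.6 |
| elm | 4.00 | 12.9 | 0.9 |
| elm | 5.00 | 14.8 | 0.9 |

(each reading ± 1 percentage point)

- reactions considered so far: substrate + enzyme -> target + enzyme; enzyme + target -> enzyme + over-reaction product
- "hardly changes" means that all values lie within two and a half points (for a concentration: within two and a half percent of the largest)

- share of target in all that became target or over-reaction product for Tuesday's, Monday's, Friday's, in this order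
- how that number moves from the first to the last of them (falls, then rises / rises, then falls / falls all the way / hardly changes / rises all the way)

Enzyme stands on both sides of both reactions, so its concentration stays put. If each rate is proportional to it, exposure is the clock of these flasks.

Now I freeze what moves little. At the last elm reading, about 15.7 % of the substrate has been converted, so I hold c(substrate) at its charge as a rough step, though Friday's exposure goes further than the elm readings do. Target then forms at a steady pace r, and c(target) is r multiplied by time. The second step is pseudo-first-order in target, with rate k·c(enzyme)·c(target), where k is its rate constant, so c(over-reaction product) grows with the square of time. Dividing one by the other cancels r: c(over-reaction product)/c(target) = k·x/2, with x the exposure. The first step's law need not be known for this.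

I call k/2 g and read it from the last elm point, at 8.50 µM·h, where target reads 14.8 % and over-reaction product 0.9 %. That gives g = 0.00715 µM⁻¹ h⁻¹, a rough reading, since each value scatters by 1 percentage point. The share of target is 1/(1 + g·x), so my own reckoning gives 98.2 % for Tuesday's, 94.6 % for Monday's and 84.8 % for Friday's.

The forecast says 97 %, 91.5 % and 75 %, so in it the share falls all the way, holding that “more exposure always favours over-reaction”. Its Friday share is lower than mine.

The simulation gives 99.6 %, 98.6 % and 95.2 %: the share falls all the way, as forecast, but Friday's stands higher than the forecast's.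

    substrate + enzyme → target + enzyme, rate k1*[substrate]^3*[enzyme]/(1 + ([substrate]/Kh1)^3) (29.0 mM, k = 18000 M⁻³ s⁻¹)
    enzyme + target → enzyme + over-reaction product (k = 3400 M⁻¹ h⁻¹)

In Friday's flask, with enzyme at 100 % throughout its 25.0 µM·h, the first step took substrate down to 65.0 % and raised target to 33.3 %, while the second step turned that growing target into 1.69 % of over-reaction product. Tuesday's flask reaches the same exposure, 25.0 µM·h, later, at 100 h, and holds the same mixture: substrate 65.0 %, target 33.3 %, over-reaction product 1.69 %.

The data are calculated for substances that don't exist; noise was put on by code.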